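The cyclobutane alternates aryl-bearing CH (C2, C4) and carbonyl-bearing CH (C1, C3), so every ring bond joins one of each. The C1–C4 bond is therefore disconnected by re-inserting a nitrogen between its two carbons, which leads back to a pyrrolidine whose C2 carries the ester and whose C5 carries the aryl group. In the key step, oxidative N-amination of this N–H pyrrolidine and loss of dinitrogen excise N1 and join C2 to C5 in one operation, closing the four-membered ring with all four configurations kept. The precursor is the racemic 2,5-cis, 3,4-cis, 2,3-trans, 4,5-trans dimethyl 3,5-diarylpyrrolidine-2,4-dicarboxylate, assembled by azomethine ylide cycloaddition to a (Z)-cinnamate.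

Key step: step 4

Remark: the target has an inversion centre (alpha head-to-tail arrangement, identical aryl groups, identical imides) and is achiral, so pyrrolidine 7 is used as the racemate and no enantioselective catalyst is needed; the SMILES of 7, 8, 9, F1 and F2 show one enantiomer for relative configuration only.

Step 1
Reactants: 1 3,4-dimethoxybenzaldehyde; 2 methyl 2-(diphenoxyphosphoryl)acetate
Product: 3 methyl (Z)-3-(3,4-dimethoxyphenyl)prop-2-enoate
Conditions: NaH, THF, −78 °C → 0 °C; chromatography to remove the minor E isomer
Reagents that add atoms: none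
Why: Z-selective Horner–Wadsworth–Emmons olefination, in which the electron-poor diaryl phosphonate makes collapse of the kinetically formed cis-oxaphosphetane faster than its equilibration, so the Z alkene should predominate.

Step 2
Reactants: 1 3,4-dimethoxybenzaldehyde; 4 methyl glycinate hydrochloride
Product: 5 methyl (E)-2-[(3,4-dimethoxybenzylidene)amino]acetate
Conditions: Et3N, 4 Å molecular sieves, CH2Cl2, rt; filtered and used crude
Reagents that add atoms: none
Why: Schiff-base condensation of the free-based amino ester with a non-enolisable aryl aldehyde, driven by water removal, should give the conjugated E aldimine.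

Step 3
Reactants: 3 methyl (Z)-3-(3,4-dimethoxyphenyl)prop-2-enoate; 5 methyl (E)-2-[(3,4-dimethoxybenzylidene)amino]acetate
Product: 7 rac-dimethyl 3,5-bis(3,4-dimethoxyphenyl)pyrrolidine-2,4-dicarboxylate (2,5-cis; 3,4-cis; 2,3-trans; 4,5-trans), via copper azomethine ylide 6 (not isolated)
Conditions: Cu(CH3CN)4PF6 (5 mol %), rac-BINAP (5.5 mol %), Et3N (10 mol %), THF, 0 °C → rt
Reagents that add atoms: none
Why: Catalytic 1,3-dipolar cycloaddition of an N-metalated azomethine ylide, in which N,O-chelation to monovalent copper fixes the W-shaped ylide (2,5-cis), the ester-bearing ylide carbon bonds to the beta-carbon of the acrylate (3-aryl, 4-ester), suprafacial addition carries the Z geometry into the 3,4-cis relationship, and the bulky bisphosphine disfavours the endo approach so that both alkene substituents end up trans to their neighbours at C2 and C5.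

Step 4
Reactants: 7 rac-dimethyl 3,5-bis(3,4-dimethoxyphenyl)pyrrolidine-2,4-dicarboxylate (2,5-cis; 3,4-cis; 2,3-trans; 4,5-trans)
Product: 10 dimethyl (1α,2α,3β,4β)-2,4-bis(3,4-dimethoxyphenyl)cyclobutane-1,3-dicarboxylate, via 1,1-diazene 8 (not isolated), via 1,4-biradical 9 (not isolated)
Conditions: PhI(OH)OTs (2.5 equiv), H2NCO2NH4 (8 equiv), CF3CH2OH, 80 °C
Reagents that add atoms: none
Why: The hypervalent iodine oxidant and ammonia released from the carbamate generate an iodonitrene that transfers nitrogen to N1 of 7, and loss of iodobenzene gives the 1,1-diazene 8, which expels dinitrogen to leave the singlet 1,4-biradical 9 with a benzylic radical at the former C5 and an ester-stabilised radical at the former C2. The closest known reaction type is the iodonitrene-mediated contraction of N–H pyrrolidines to cyclobutanes, a one-pot form of the classical oxidation of N-aminopyrrolidines. The four-membered ring closes by direct radical–radical combination of the two termini (pyrrolidine C2–C5, which is the C1–C4 bond of the cyclobutane), a near-barrierless collapse of a singlet pair born with its ends held close by the ring it came from. No new stereocentre is created: pyrrolidine C3 and C4 are untouched and keep their cis relationship, and the two radical carbons should re-form their original configurations because collapse is faster than rotation about the C2–C3 and C4–C5 bonds. The step needs this retention, and it needs recombination to win over scission of the C3–C4 bond (which would return two cinnamate molecules); both rest on the singlet spin state inherited from 8 and on the short lifetime of a biradical whose termini are generated within bonding distance. Because the product is centrosymmetric, both enantiomers of 7 converge on the same achiral cyclobutane 10.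

Step 5
Reactants: 10 dimethyl (1α,2α,3β,4β)-2,4-bis(3,4-dimethoxyphenyl)cyclobutane-1,3-dicarboxylate
Product: 11 (1α,2α,3β,4β)-2,4-bis(3,4-dimethoxyphenyl)cyclobutane-1,3-dicarboxylic acid
Conditions: LiOH·H2O (6 equiv), THF/MeOH/H2O, 40 °C; then 1 M HCl
Reagents that add atoms: lithium hydroxide, [Li+].[OH-]
Why: Saponification (acyl–oxygen ester hydrolysis) should be faster than enolisation of the ring esters, and each carboxylate once formed resists deprotonation at its alpha carbon, so the configuration is kept.

Step 6
Reactants: 11 (1α,2α,3β,4β)-2,4-bis(3,4-dimethoxyphenyl)cyclobutane-1,3-dicarboxylic acid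
Product: 12 (1α,2α,3β,4β)-2,4-bis(3,4-dimethoxyphenyl)cyclobutane-1,3-dicarbonyl dichloride
Conditions: (COCl)2 (4 equiv), DMF (cat.), CH2Cl2, 0 °C → rt; concentrated and used crude
Reagents that add atoms: oxalyl chloride, O=C(Cl)C(Cl)=O
Why: Acid chloride formation through the Vilsmeier-type chloroiminium catalyst runs without base, so no ketene can form to epimerise the alpha carbons, and no Lewis acid is present to trigger Friedel–Crafts acylation of the dimethoxyphenyl rings.

Step 7
Reactants: 12 (1α,2α,3β,4β)-2,4-bis(3,4-dimethoxyphenyl)cyclobutane-1,3-dicarbonyl dichloride; 13 5,6-dihydropyridin-2(1H)-one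
Product: 15 1,1'-{[(1α,2α,3β,4β)-2,4-bis(3,4-dimethoxyphenyl)cyclobutane-1,3-diyl]dicarbonyl}bis(5,6-dihydropyridin-2(1H)-one), via lithium lactamate 14 (not isolated)
Conditions: 13 (2.4 equiv), LiN(SiMe3)2 (2.2 equiv), THF, −78 °C; then 12 in THF, −78 °C; AcOH quench at −78 °C
Reagents that add atoms: none
Why: N-acylation of a lithium lactamate by an acid chloride (imide formation) should be much faster at −78 °C than conjugate addition or alpha-deprotonation, and keeping the lactam in slight excess over the base leaves no free amide base.

Compound list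
1 | 3,4-dimethoxybenzaldehyde | COc1ccc(C=O)cc1OC | starting material
2 | methyl 2-(diphenoxyphosphoryl)acetate | O=P(Oc1ccccc1)(Oc1ccccc1)CC(=O)OC | starting material
3 | methyl (Z)-3-(3,4-dimethoxyphenyl)prop-2-enoate | COC(=O)/C=C\c1ccc(OC)c(OC)c1 | intermediate
4 | methyl glycinate hydrochloride | COC(=O)CN.Cl | starting material
5 | methyl (E)-2-[(3,4-dimethoxybenzylidene)amino]acetate | COC(=O)C/N=C/c1ccc(OC)c(OC)c1 | intermediate
6 | copper azomethine ylide of 5 (N,O-chelated, W-shaped; bisphosphine ligand not drawn) | COC(=O)[CH-]/N=C/c1ccc(OC)c(OC)c1.[Cu+] | intermediate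
7 | rac-dimethyl 3,5-bis(3,4-dimethoxyphenyl)pyrrolidine-2,4-dicarboxylate; 2-ester and 5-aryl on one face, 3-aryl and 4-ester on the other | COc1ccc([C@H]2[C@H](C(=O)OC)[C@H](c3ccc(OC)c(OC)c3)[C@@H](C(=O)OC)N2)cc1OC | intermediate
8 | 1,1-diazene of 7 (ring nitrogen doubly bonded to a terminal nitrogen; configuration as in 7) | COc1ccc([C@H]2[C@H](C(=O)OC)[C@H](c3ccc(OC)c(OC)c3)[C@@H](C(=O)OC)[N+]2=[N-])cc1OC | intermediate
9 | singlet 1,4-biradical MeO2C–CH•–CH(Ar)–CH(CO2Me)–CH•–Ar (Ar = 3,4-dimethoxyphenyl; the two central centres as in 7) | COc1ccc([CH][C@H](C(=O)OC)[C@H](c2ccc(OC)c(OC)c2)[CH]C(=O)OC)cc1OC | intermediate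
10 | dimethyl (1α,2α,3β,4β)-2,4-bis(3,4-dimethoxyphenyl)cyclobutane-1,3-dicarboxylate (esters trans to each other, aryls trans to each other; achiral) | COc1ccc([C@H]2[C@H](C(=O)OC)[C@H](c3ccc(OC)c(OC)c3)[C@H]2C(=O)OC)cc1OC | intermediate
11 | (1α,2α,3β,4β)-2,4-bis(3,4-dimethoxyphenyl)cyclobutane-1,3-dicarboxylic acid | COc1ccc([C@H]2[C@H](C(=O)O)[C@H](c3ccc(OC)c(OC)c3)[C@H]2C(=O)O)cc1OC | intermediate
12 | (1α,2α,3β,4β)-2,4-bis(3,4-dimethoxyphenyl)cyclobutane-1,3-dicarbonyl dichloride | COc1ccc([C@H]2[C@H](C(=O)Cl)[C@H](c3ccc(OC)c(OC)c3)[C@H]2C(=O)Cl)cc1OC | intermediate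
13 | 5,6-dihydropyridin-2(1H)-one | O=C1C=CCCN1 | starting material
14 | lithium salt of 5,6-dihydropyridin-2(1H)-one (N-lithiated) | [Li+].O=C1C=CCC[N-]1 | intermediate
15 | 1,1'-{[(1α,2α,3β,4β)-2,4-bis(3,4-dimethoxyphenyl)cyclobutane-1,3-diyl]dicarbonyl}bis(5,6-dihydropyridin-2(1H)-one) | COc1ccc([C@H]2[C@H](C(=O)N3CCC=CC3=O)[C@H](c3ccc(OC)c(OC)c3)[C@H]2C(=O)N2CCC=CC2=O)cc1OC | target

Total step count: 7
Longest linear sequence: 6 steps (1 → 3 → 7 → 10 → 11 → 12 → 15; the branch through 5 is equally long)

Steps most likely to fail

Step 4 (key step). Three processes may compete: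
- scission of the former C3–C4 bond of the biradical, which returns two cinnamate molecules;
- bond rotation before collapse, which would leak into other cyclobutane diastereomers;
- oxidation of the electron-rich dimethoxyphenyl rings, or dehydrogenation of the amine, by the iodine oxidant before nitrogen transfer.

The fallback sets out from 7 and builds the same diazene stepwise, without an aryl-oxidising reagent and at lower temperature. N-nitrosation with tert-butyl nitrite in CH2Cl2 at rt should give rac-dimethyl 3,5-bis(3,4-dimethoxyphenyl)-1-nitrosopyrrolidine-2,4-dicarboxylate F1. Reduction with Zn dust in AcOH at 0 °C should give rac-dimethyl 1-amino-3,5-bis(3,4-dimethoxyphenyl)pyrrolidine-2,4-dicarboxylate F2. Oxidation of this 1,1-disubstituted hydrazine with yellow HgO in CH2Cl2 at 0 °C → rt generates the diazene 8, which loses dinitrogen and closes to the cyclobutane; the route is rejoined at 10.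

Step 3. The pyrrolidine configuration may erode in three ways:
- a stepwise Michael–Mannich pathway or base-mediated isomerisation of the Z alkene, which loses the 3,4-cis relationship;
- incomplete exo preference;
- sluggish reaction of the beta-aryl acrylate.

Each would lead, after step 4, to a different cyclobutane diastereomer. The relative configuration of 7 would be checked by NOE or crystallography before step 4. The fallback sets out from 1 and abandons the nitrogen-deletion logic, so it serves only to supply material for steps 6 and 7. Knoevenagel–Doebner condensation with malonic acid (pyridine, cat. piperidine, 100 °C) should give (E)-3-(3,4-dimethoxyphenyl)prop-2-enoic acid F3. Irradiation of its head-to-tail stacked crystals (λ > 300 nm, solid state) should give the centrosymmetric head-to-tail dimer by topochemical [2+2] photodimerisation; the route is rejoined at 11.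

Step 7. Three processes may interfere:
- epimerisation alpha to the acyl chloride through ketene formation by the basic lactamate;
- conjugate addition of the lactamate to the enone of the product or of another lactam molecule;
- incomplete double acylation.

The fallback sets out from 12 and builds the unsaturated lactam rings after the C–N bonds are in place. Aminolysis with excess but-3-en-1-amine in CH2Cl2 at 0 °C should give (1α,2α,3β,4β)-N,N'-di(but-3-en-1-yl)-2,4-bis(3,4-dimethoxyphenyl)cyclobutane-1,3-dicarboxamide F4. N-deprotonation with LiN(SiMe3)2 and acylation with acryloyl chloride in THF at −78 °C should give (1α,2α,3β,4β)-N,N'-diacryloyl-N,N'-di(but-3-en-1-yl)-2,4-bis(3,4-dimethoxyphenyl)cyclobutane-1,3-dicarboxamide F5. Double ring-closing metathesis with the second-generation Grubbs catalyst [RuCl2(=CHPh)(PCy3)(1,3-dimesitylimidazolidin-2-ylidene)] in CH2Cl2 at 40 °C closes both dihydropyridinone rings; the route is rejoined at 15.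

Further compounds
F1 | step 4 | rac-dimethyl 3,5-bis(3,4-dimethoxyphenyl)-1-nitrosopyrrolidine-2,4-dicarboxylate (configuration as in 7) | COc1ccc([C@H]2[C@H](C(=O)OC)[C@H](c3ccc(OC)c(OC)c3)[C@@H](C(=O)OC)N2N=O)cc1OC
F2 | step 4 | rac-dimethyl 1-amino-3,5-bis(3,4-dimethoxyphenyl)pyrrolidine-2,4-dicarboxylate (configuration as in 7) | COc1ccc([C@H]2[C@H](C(=O)OC)[C@H](c3ccc(OC)c(OC)c3)[C@@H](C(=O)OC)N2N)cc1OC
F3 | step 3 | (E)-3-(3,4-dimethoxyphenyl)prop-2-enoic acid | COc1ccc(/C=C/C(=O)O)cc1OC
F4 | step 7 | (1α,2α,3β,4β)-N,N'-di(but-3-en-1-yl)-2,4-bis(3,4-dimethoxyphenyl)cyclobutane-1,3-dicarboxamide | COc1ccc([C@H]2[C@H](C(=O)NCCC=C)[C@H](c3ccc(OC)c(OC)c3)[C@H]2C(=O)NCCC=C)cc1OC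
F5 | step 7 | (1α,2α,3β,4β)-N,N'-diacryloyl-N,N'-di(but-3-en-1-yl)-2,4-bis(3,4-dimethoxyphenyl)cyclobutane-1,3-dicarboxamide | COc1ccc([C@H]2[C@H](C(=O)N(CCC=C)C(=O)C=C)[C@H](c3ccc(OC)c(OC)c3)[C@H]2C(=O)N(CCC=C)C(=O)C=C)cc1OC
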